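**Retrosynthetic overview**

1. Enabling feature: the cis-oxirane C6–C7 sits between the carbinols C5 and C8 inside a 24-membered lactone ring (C1–C23 plus the ring oxygen) whose only other unsaturations are two Z-olefins (C2=C3, C18=C19). A cis-oxirane maps back to a Z-alkene and this to a ring alkyne, so the C6–C7 bond is made as C6≡C7 by ring-closing alkyne metathesis of an open-chain diyne ester; the catalyst ignores olefins and a ring of this size holds a linear alkyne without strain.
2. After ring closure: Lindlar reduction to the 6Z-alkene, release of C8–OH, then one hydroxyl-directed epoxidation that relays C6 and C7 from C8 (A1,3 strain), then desilylation.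
3. Diyne ester 29 comes from esterification of Z-enoic acid 10 (C1–C6 plus methyl cap) with alcohol 27 (C7–C24 plus methyl cap).
4. Acid 10 comes from but-2-ynal (catalytic allylation sets C5, Still–Gennari sets 2Z). Alcohol 27 comes from methyl (R)-glycidate (C9 bought) plus a nonenyl Grignard reagent, ynone transfer hydrogenation (C8 by catalyst), and a Z-Wittig reaction with the ylide from (R)-hex-5-en-2-ol (C23 bought).
5. Ring order: 24-membered macrocycle first (step 17), oxirane last (step 20).

Key step: step 17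

Remark: atoms are numbered along the seco acid throughout (C1 lactone carbonyl, C23 lactone carbinol, C24 methyl), and macrocycles are named as 23-olides. But-2-ynal is taken as a commercial material (otherwise from but-2-yn-1-ol and MnO2), and the catalysts are bought or made by known procedures.

**Route**

Step 1
Reactants: 1 but-2-ynal; 2 allyltributylstannane
Product: 3 (S)-hept-1-en-5-yn-4-ol
Conditions: (S)-BINOL (20 mol %), Ti(OiPr)4 (10 mol %), 4 Å MS, CH2Cl2, −20 °C; aq. NaHCO3
Reagents that add atoms: none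
Why: Keck asymmetric allylation, in which the (S)-BINOL–titanium complex should shield one aldehyde face so that allyl transfer from tin sets C5 as the (S)-carbinol, the same facial sense as with other unsaturated aldehydes.

Step 2
Reactants: 3 (S)-hept-1-en-5-yn-4-ol
Product: 4 (S)-tert-butyl(hept-1-en-5-yn-4-yloxy)dimethylsilane
Conditions: TBSCl, imidazole, DMF, 0 °C to rt
Reagents that add atoms: tert-butyldimethylsilyl chloride CC(C)(C)[Si](C)(C)Cl
Why: Imidazole-promoted silylation of a secondary alcohol, which does not touch the stereocentre.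

Step 3
Reactants: 4 (S)-tert-butyl(hept-1-en-5-yn-4-yloxy)dimethylsilane
Product: 6 (S)-3-[(tert-butyldimethylsilyl)oxy]hex-4-ynal, via vicinal diol 5 (not isolated)
Conditions: OsO4 (2 mol %), NaIO4, 2,6-lutidine, dioxane/H2O (3:1), rt
Reagents that add atoms: osmium tetroxide O=[Os](=O)(=O)=O (source of the aldehyde oxygen; re-oxidised by sodium periodate [Na+].[O-]I(=O)(=O)=O)
Why: Lemieux–Johnson cleavage, in which OsO4 dihydroxylates the terminal alkene (the internal alkyne is inert to it) and periodate cleaves the diol, with 2,6-lutidine buffering the medium for the silyl ether.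

Step 4
Reactants: 6 (S)-3-[(tert-butyldimethylsilyl)oxy]hex-4-ynal; 7 methyl bis(2,2,2-trifluoroethyl)phosphonoacetate
Product: 9 methyl (2Z,5S)-5-[(tert-butyldimethylsilyl)oxy]oct-2-en-6-ynoate, via potassium phosphonate carbanion 8 (not isolated)
Conditions: KHMDS, 18-crown-6, THF, −78 °C
Reagents that add atoms: none
Why: Still–Gennari olefination, in which the electron-poor phosphonate and the dissociated potassium ion make elimination from the kinetic adduct fast and so give the (Z)-enoate, while the low temperature protects the β-silyloxy aldehyde from elimination.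

Step 5
Reactants: 9 methyl (2Z,5S)-5-[(tert-butyldimethylsilyl)oxy]oct-2-en-6-ynoate
Product: 10 (2Z,5S)-5-[(tert-butyldimethylsilyl)oxy]oct-2-en-6-ynoic acid
Conditions: LiOH, THF/H2O (3:1), 0 °C to rt; then 1 M HCl to pH 4
Reagents that add atoms: lithium hydroxide [Li+].[OH-]
Why: Saponification of a methyl ester, which at 0 °C should leave the Z-geometry, the TBS ether and C5 unchanged.

Step 6
Reactants: 11 (R)-hex-5-en-2-ol
Product: 12 (R)-6-bromohexan-2-ol
Conditions: HBr (g), dibenzoyl peroxide (cat.), pentane, 0 °C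
Reagents that add atoms: hydrogen bromide Br
Why: Radical-chain anti-Markovnikov hydrobromination (peroxide effect) places bromine on the terminal carbon, and the remote carbinol centre is not involved.

Step 7
Reactants: 12 (R)-6-bromohexan-2-ol
Product: 13 [(5R)-5-hydroxyhexyl]triphenylphosphonium bromide
Conditions: PPh3, MeCN, reflux
Reagents that add atoms: triphenylphosphine c1ccc(cc1)P(c1ccccc1)c1ccccc1
Why: SN2 quaternisation of triphenylphosphine by the primary bromide, which tolerates the free secondary alcohol.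

Step 8
Reactants: 14 9-bromonon-1-ene; 15 methyl (R)-oxirane-2-carboxylate
Product: 17 methyl (R)-2-hydroxydodec-11-enoate, via non-8-enylmagnesium bromide 16 (not isolated)
Conditions: Mg, THF, rt; then CuI (10 mol %), 15, THF, −40 °C; aq. NH4Cl
Reagents that add atoms: none
Why: Copper-catalysed Grignard opening of the terminal epoxide at its CH2 carbon (faster than ester addition at low temperature) leaves the C–O bond at the stereocentre intact, so the bought (R)-centre becomes C9.

Step 9
Reactants: 17 methyl (R)-2-hydroxydodec-11-enoate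
Product: 18 methyl (R)-2-[(tert-butyldimethylsilyl)oxy]dodec-11-enoate
Conditions: TBSCl, imidazole, DMF, rt
Reagents that add atoms: tert-butyldimethylsilyl chloride CC(C)(C)[Si](C)(C)Cl
Why: Imidazole-promoted silylation of the α-hydroxy ester, which does not touch the stereocentre.

Step 10
Reactants: 18 methyl (R)-2-[(tert-butyldimethylsilyl)oxy]dodec-11-enoate
Product: 19 (R)-2-[(tert-butyldimethylsilyl)oxy]-N-methoxy-N-methyldodec-11-enamide
Conditions: MeNH(OMe)·HCl, iPrMgCl, THF, −20 to 0 °C
Reagents that add atoms: N,O-dimethylhydroxylamine hydrochloride CNOC.Cl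
Why: Weinreb amide formation by aminolysis of the ester with the chloromagnesium amide, under conditions that should not epimerise the α-silyloxy centre.

Step 11
Reactants: 19 (R)-2-[(tert-butyldimethylsilyl)oxy]-N-methoxy-N-methyldodec-11-enamide; 20 prop-1-ynylmagnesium bromide
Product: 21 (R)-5-[(tert-butyldimethylsilyl)oxy]pentadec-14-en-2-yn-4-one
Conditions: THF, 0 °C; aq. NH4Cl
Reagents that add atoms: none
Why: Alkynyl Grignard addition to a Weinreb amide stops at the chelated tetrahedral adduct, which gives the ynone on work-up without over-addition.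

Step 12
Reactants: 21 (R)-5-[(tert-butyldimethylsilyl)oxy]pentadec-14-en-2-yn-4-one
Product: 22 (4R,5R)-5-[(tert-butyldimethylsilyl)oxy]pentadec-14-en-2-yn-4-ol
Conditions: Ru[(S,S)-TsDPEN](p-cymene) (preformed amido complex, 2 mol %), iPrOH, rt
Reagents that add atoms: none
Why: Noyori asymmetric transfer hydrogenation of an ynone, in which the (S,S)-catalyst should deliver hydride under catalyst control to give the C8 carbinol syn to the C9 silyl ether, without reducing the alkyne or the terminal alkene.

Step 13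
Reactants: 22 (4R,5R)-5-[(tert-butyldimethylsilyl)oxy]pentadec-14-en-2-yn-4-ol
Product: 23 (4R,5R)-5-[(tert-butyldimethylsilyl)oxy]-4-[(triethylsilyl)oxy]pentadec-14-en-2-yne
Conditions: TESCl, imidazole, DMAP (cat.), CH2Cl2, 0 °C
Reagents that add atoms: chlorotriethylsilane CC[Si](Cl)(CC)CC
Why: Silylation of the propargylic alcohol with the more labile TES group, so that C8–O can later be freed selectively beside the two TBS ethers.

Step 14
Reactants: 23 (4R,5R)-5-[(tert-butyldimethylsilyl)oxy]-4-[(triethylsilyl)oxy]pentadec-14-en-2-yne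
Product: 25 (10R,11R)-10-[(tert-butyldimethylsilyl)oxy]-11-[(triethylsilyl)oxy]tetradec-12-ynal, via vicinal diol 24 (not isolated)
Conditions: OsO4 (2 mol %), NaIO4, 2,6-lutidine, dioxane/H2O (3:1), rt
Reagents that add atoms: osmium tetroxide O=[Os](=O)(=O)=O (source of the aldehyde oxygen; re-oxidised by sodium periodate [Na+].[O-]I(=O)(=O)=O)
Why: Lemieux–Johnson cleavage of the only alkene present, with the internal alkyne inert to OsO4 and the buffered medium sparing both silyl ethers.

Step 15
Reactants: 25 (10R,11R)-10-[(tert-butyldimethylsilyl)oxy]-11-[(triethylsilyl)oxy]tetradec-12-ynal; 13 [(5R)-5-hydroxyhexyl]triphenylphosphonium bromide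
Product: 27 (2R,6Z,16R,17R)-16-[(tert-butyldimethylsilyl)oxy]-17-[(triethylsilyl)oxy]icos-6-en-18-yn-2-ol, via ylide alkoxide 26 (not isolated)
Conditions: 13, NaHMDS (2 equiv per 13), THF, 0 °C; then 25, −78 °C to rt
Reagents that add atoms: none
Why: Wittig olefination with a non-stabilised ylide under lithium-free conditions should give the (Z)-alkene through the kinetic cis-oxaphosphetane, and the second equivalent of base holds the carbinol as its alkoxide so that C23 needs no protecting group.

Step 16
Reactants: 10 (2Z,5S)-5-[(tert-butyldimethylsilyl)oxy]oct-2-en-6-ynoic acid; 27 (2R,6Z,16R,17R)-16-[(tert-butyldimethylsilyl)oxy]-17-[(triethylsilyl)oxy]icos-6-en-18-yn-2-ol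
Product: 29 (2R,6Z,16R,17R)-16-[(tert-butyldimethylsilyl)oxy]-17-[(triethylsilyl)oxy]icos-6-en-18-yn-2-yl (2Z,5S)-5-[(tert-butyldimethylsilyl)oxy]oct-2-en-6-ynoate, via mixed anhydride 28 (not isolated)
Conditions: 2,4,6-trichlorobenzoyl chloride, Et3N, toluene, rt; then 27, DMAP, toluene, rt
Reagents that add atoms: none
Why: Yamaguchi esterification, in which DMAP attacks the mixed anhydride at the enoyl carbonyl and passes the acyl group to the secondary alcohol with retention at C23.

Step 17
Reactants: 29 (2R,6Z,16R,17R)-16-[(tert-butyldimethylsilyl)oxy]-17-[(triethylsilyl)oxy]icos-6-en-18-yn-2-yl (2Z,5S)-5-[(tert-butyldimethylsilyl)oxy]oct-2-en-6-ynoate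
Product: 30 (2Z,5S,8R,9R,18Z,23R)-5,9-bis[(tert-butyldimethylsilyl)oxy]-8-[(triethylsilyl)oxy]tetracosa-2,18-dien-6-yn-23-olide
Conditions: Mo(≡C–C6H4-4-OMe)(OSiPh3)3 (15 mol %), 5 Å MS, toluene (2 mM), rt to 80 °C
Reagents that add atoms: none
Why: The molybdenum alkylidyne adds to one methyl-capped alkyne of 29 in a [2+2] step, the molybdacyclobutadiene cycloreverts with loss of but-2-yne, and the substrate-bound alkylidyne repeats the sequence on the second alkyne, which forms the C6–C7 bond as a triple bond. The closest known reaction type is ring-closing alkyne metathesis of methyl-capped diyne esters that carry propargylic silyl ethers to macrocyclic cycloalkynes with silanolate-ligated molybdenum alkylidynes. One ring is closed, the 24-membered lactone ring (C1–C23 plus the ester oxygen), by intramolecular end-to-end metathesis with both alkyne carbons inside the ring, and a ring of this size takes the linear C5–C6≡C7–C8 unit without strain. No stereocentre is formed, but the ring alkyne fixes what follows, since syn semi-hydrogenation can only give the Z-alkene that becomes the cis-oxirane. The step needs chemoselectivity for the alkynes over the two Z-olefins, the ester and the silyl ethers, and ring closure over oligomerisation: the alkylidyne does not engage olefins, so C2=C3 and C18=C19 keep their geometry, the molecular sieves trap but-2-yne and pull the equilibrium forward, and millimolar dilution favours the monomeric ring.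

Step 18
Reactants: 30 (2Z,5S,8R,9R,18Z,23R)-5,9-bis[(tert-butyldimethylsilyl)oxy]-8-[(triethylsilyl)oxy]tetracosa-2,18-dien-6-yn-23-olide
Product: 31 (2Z,5S,6Z,8R,9R,18Z,23R)-5,9-bis[(tert-butyldimethylsilyl)oxy]-8-[(triethylsilyl)oxy]tetracosa-2,6,18-trien-23-olide
Conditions: H2 (1 atm), Lindlar catalyst, quinoline, EtOAc, rt
Reagents that add atoms: none
Why: Lindlar semi-hydrogenation adds hydrogen syn to the ring alkyne on the poisoned palladium surface and should stop at the (Z)-alkene, leaving the existing Z-olefins unreduced.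

Step 19
Reactants: 31 (2Z,5S,6Z,8R,9R,18Z,23R)-5,9-bis[(tert-butyldimethylsilyl)oxy]-8-[(triethylsilyl)oxy]tetracosa-2,6,18-trien-23-olide
Product: 32 (2Z,5S,6Z,8R,9R,18Z,23R)-5,9-bis[(tert-butyldimethylsilyl)oxy]-8-hydroxytetracosa-2,6,18-trien-23-olide
Conditions: PPTS, MeOH/CH2Cl2 (1:1), 0 °C
Reagents that add atoms: none
Why: Acid-catalysed methanolysis cleaves a secondary TES ether much faster than secondary TBS ethers, so only the C8 hydroxyl is freed.

Step 20
Reactants: 32 (2Z,5S,6Z,8R,9R,18Z,23R)-5,9-bis[(tert-butyldimethylsilyl)oxy]-8-hydroxytetracosa-2,6,18-trien-23-olide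
Product: 33 (2Z,5S,6R,7R,8R,9R,18Z,23R)-5,9-bis[(tert-butyldimethylsilyl)oxy]-6,7-epoxy-8-hydroxytetracosa-2,18-dien-23-olide
Conditions: VO(acac)2 (10 mol %), t-BuOOH (decane), CH2Cl2, 0 °C to rt
Reagents that add atoms: tert-butyl hydroperoxide CC(C)(C)OO
Why: Vanadium-catalysed hydroxyl-directed epoxidation, in which the vanadium-bound C8 alkoxide delivers the peroxide oxygen intramolecularly while A(1,3) strain with C5 holds C8–H in the plane of the Z-alkene, so oxygen should arrive on the face that carries C8–O (threo epoxy alcohol, the target's configuration at C6 and C7) with syn addition keeping the oxirane cis, and the C2=C3 and C18=C19 olefins, which lack a free allylic hydroxyl, are left alone.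

Step 21
Reactants: 33 (2Z,5S,6R,7R,8R,9R,18Z,23R)-5,9-bis[(tert-butyldimethylsilyl)oxy]-6,7-epoxy-8-hydroxytetracosa-2,18-dien-23-olide
Product: 34 AKML B, (2Z,5S,6S,7R,8S,9R,18Z,23R)-6,7-epoxy-5,8,9-trihydroxytetracosa-2,18-dien-23-olide
Conditions: HF·pyridine, pyridine, THF, 0 °C to rt
Reagents that add atoms: none
Why: Fluoride-mediated cleavage of the two secondary TBS ethers under pyridine-buffered conditions, which should spare the oxirane, the lactone and the Z-enoate.

**Compound list**

1 | but-2-ynal | CC#CC=O | starting material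
2 | allyltributylstannane | C=CC[Sn](CCCC)(CCCC)CCCC | starting material
3 | (S)-hept-1-en-5-yn-4-ol | CC#C[C@@H](O)CC=C | intermediate
4 | (S)-tert-butyl(hept-1-en-5-yn-4-yloxy)dimethylsilane | CC#C[C@@H](O[Si](C)(C)C(C)(C)C)CC=C | intermediate
5 | (4S)-4-[(tert-butyldimethylsilyl)oxy]hept-5-yne-1,2-diol (both C2 epimers) | CC#C[C@@H](O[Si](C)(C)C(C)(C)C)CC(O)CO | intermediate (not isolated)
6 | (S)-3-[(tert-butyldimethylsilyl)oxy]hex-4-ynal | CC#C[C@@H](O[Si](C)(C)C(C)(C)C)CC=O | intermediate
7 | methyl bis(2,2,2-trifluoroethyl)phosphonoacetate | COC(=O)CP(=O)(OCC(F)(F)F)OCC(F)(F)F | starting material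
8 | potassium carbanion of 7 | [K+].COC(=O)[CH-]P(=O)(OCC(F)(F)F)OCC(F)(F)F | intermediate (not isolated)
9 | methyl (2Z,5S)-5-[(tert-butyldimethylsilyl)oxy]oct-2-en-6-ynoate | CC#C[C@@H](O[Si](C)(C)C(C)(C)C)C/C=C\C(=O)OC | intermediate
10 | (2Z,5S)-5-[(tert-butyldimethylsilyl)oxy]oct-2-en-6-ynoic acid | CC#C[C@@H](O[Si](C)(C)C(C)(C)C)C/C=C\C(=O)O | intermediate
11 | (R)-hex-5-en-2-ol | C[C@@H](O)CCC=C | starting material
12 | (R)-6-bromohexan-2-ol | C[C@@H](O)CCCCBr | intermediate
13 | [(5R)-5-hydroxyhexyl]triphenylphosphonium bromide | C[C@@H](O)CCCC[P+](c1ccccc1)(c1ccccc1)c1ccccc1.[Br-] | intermediate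
14 | 9-bromonon-1-ene | C=CCCCCCCCBr | starting material
15 | methyl (R)-oxirane-2-carboxylate (methyl (R)-glycidate) | COC(=O)[C@H]1CO1 | starting material
16 | non-8-enylmagnesium bromide | C=CCCCCCCC[Mg]Br | intermediate (not isolated)
17 | methyl (R)-2-hydroxydodec-11-enoate | C=CCCCCCCCC[C@@H](O)C(=O)OC | intermediate
18 | methyl (R)-2-[(tert-butyldimethylsilyl)oxy]dodec-11-enoate | C=CCCCCCCCC[C@@H](O[Si](C)(C)C(C)(C)C)C(=O)OC | intermediate
19 | (R)-2-[(tert-butyldimethylsilyl)oxy]-N-methoxy-N-methyldodec-11-enamide | C=CCCCCCCCC[C@@H](O[Si](C)(C)C(C)(C)C)C(=O)N(C)OC | intermediate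
20 | prop-1-ynylmagnesium bromide | CC#C[Mg]Br | starting material
21 | (R)-5-[(tert-butyldimethylsilyl)oxy]pentadec-14-en-2-yn-4-one | C=CCCCCCCCC[C@@H](O[Si](C)(C)C(C)(C)C)C(=O)C#CC | intermediate
22 | (4R,5R)-5-[(tert-butyldimethylsilyl)oxy]pentadec-14-en-2-yn-4-ol | C=CCCCCCCCC[C@@H](O[Si](C)(C)C(C)(C)C)[C@H](O)C#CC | intermediate
23 | (4R,5R)-5-[(tert-butyldimethylsilyl)oxy]-4-[(triethylsilyl)oxy]pentadec-14-en-2-yne | C=CCCCCCCCC[C@@H](O[Si](C)(C)C(C)(C)C)[C@H](O[Si](CC)(CC)CC)C#CC | intermediate
24 | (11R,12R)-11-[(tert-butyldimethylsilyl)oxy]-12-[(triethylsilyl)oxy]pentadec-13-yne-1,2-diol (both C2 epimers) | OCC(O)CCCCCCCC[C@@H](O[Si](C)(C)C(C)(C)C)[C@H](O[Si](CC)(CC)CC)C#CC | intermediate (not isolated)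
25 | (10R,11R)-10-[(tert-butyldimethylsilyl)oxy]-11-[(triethylsilyl)oxy]tetradec-12-ynal | O=CCCCCCCCC[C@@H](O[Si](C)(C)C(C)(C)C)[C@H](O[Si](CC)(CC)CC)C#CC | intermediate
26 | sodium (R)-6-(triphenylphosphoranylidene)hexan-2-olate | C[C@@H]([O-])CCCC=P(c1ccccc1)(c1ccccc1)c1ccccc1.[Na+] | intermediate (not isolated)
27 | (2R,6Z,16R,17R)-16-[(tert-butyldimethylsilyl)oxy]-17-[(triethylsilyl)oxy]icos-6-en-18-yn-2-ol | C[C@@H](O)CCC/C=C\CCCCCCCC[C@@H](O[Si](C)(C)C(C)(C)C)[C@H](O[Si](CC)(CC)CC)C#CC | intermediate
28 | (2Z,5S)-5-[(tert-butyldimethylsilyl)oxy]oct-2-en-6-ynoic 2,4,6-trichlorobenzoic anhydride | CC#C[C@@H](O[Si](C)(C)C(C)(C)C)C/C=C\C(=O)OC(=O)c1c(Cl)cc(Cl)cc1Cl | intermediate (not isolated)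
29 | (2R,6Z,16R,17R)-16-[(tert-butyldimethylsilyl)oxy]-17-[(triethylsilyl)oxy]icos-6-en-18-yn-2-yl (2Z,5S)-5-[(tert-butyldimethylsilyl)oxy]oct-2-en-6-ynoate | CC#C[C@@H](O[Si](C)(C)C(C)(C)C)C/C=C\C(=O)O[C@H](C)CCC/C=C\CCCCCCCC[C@@H](O[Si](C)(C)C(C)(C)C)[C@H](O[Si](CC)(CC)CC)C#CC | intermediate
30 | (2Z,5S,8R,9R,18Z,23R)-5,9-bis[(tert-butyldimethylsilyl)oxy]-8-[(triethylsilyl)oxy]tetracosa-2,18-dien-6-yn-23-olide | C[C@@H]1CCC/C=C\CCCCCCCC[C@@H](O[Si](C)(C)C(C)(C)C)[C@H](O[Si](CC)(CC)CC)C#C[C@@H](O[Si](C)(C)C(C)(C)C)C/C=C\C(=O)O1 | intermediate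
31 | (2Z,5S,6Z,8R,9R,18Z,23R)-5,9-bis[(tert-butyldimethylsilyl)oxy]-8-[(triethylsilyl)oxy]tetracosa-2,6,18-trien-23-olide | C[C@@H]1CCC/C=C\CCCCCCCC[C@@H](O[Si](C)(C)C(C)(C)C)[C@H](O[Si](CC)(CC)CC)/C=C\[C@@H](O[Si](C)(C)C(C)(C)C)C/C=C\C(=O)O1 | intermediate
32 | (2Z,5S,6Z,8R,9R,18Z,23R)-5,9-bis[(tert-butyldimethylsilyl)oxy]-8-hydroxytetracosa-2,6,18-trien-23-olide | C[C@@H]1CCC/C=C\CCCCCCCC[C@@H](O[Si](C)(C)C(C)(C)C)[C@H](O)/C=C\[C@@H](O[Si](C)(C)C(C)(C)C)C/C=C\C(=O)O1 | intermediate
33 | (2Z,5S,6R,7R,8R,9R,18Z,23R)-5,9-bis[(tert-butyldimethylsilyl)oxy]-6,7-epoxy-8-hydroxytetracosa-2,18-dien-23-olide | C[C@@H]1CCC/C=C\CCCCCCCC[C@@H](O[Si](C)(C)C(C)(C)C)[C@H](O)[C@H]2O[C@H]2[C@@H](O[Si](C)(C)C(C)(C)C)C/C=C\C(=O)O1 | intermediate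
34 | AKML B, (2Z,5S,6S,7R,8S,9R,18Z,23R)-6,7-epoxy-5,8,9-trihydroxytetracosa-2,18-dien-23-olide | C[C@@H]1CCC/C=C\CCCCCCCC[C@@H](O)[C@H](O)[C@H]2O[C@H]2[C@@H](O)C/C=C\C(=O)O1 | target

**Step count and risks**

Total step count: 21. Longest linear sequence: 14 steps (steps 8–15, then 16–21).

Steps most likely to fail:

1. Step 17 (ring-closing alkyne metathesis). What may go wrong: both alkyne ends sit next to branched silyloxy carbons, so turnover may stall under the high dilution that ring closure needs, and intermolecular metathesis may then give oligomers. Fallback: form the C6≡C7 bond intermolecularly and close the ring at the lactone instead. It sets out from alcohol 27 and methyl ester 9. Alkyne cross-metathesis of 27 with an excess of 9 (an alcohol-tolerant molybdenum alkylidyne with a tripodal silanolate ligand, toluene, 5 Å MS, run concentrated) should give methyl (2Z,5S,8R,9R,18Z,23R)-5,9-bis[(tert-butyldimethylsilyl)oxy]-23-hydroxy-8-[(triethylsilyl)oxy]tetracosa-2,18-dien-6-ynoate F1. Saponification (LiOH, THF/H2O, 0 °C) should give the seco acid (2Z,5S,8R,9R,18Z,23R)-5,9-bis[(tert-butyldimethylsilyl)oxy]-23-hydroxy-8-[(triethylsilyl)oxy]tetracosa-2,18-dien-6-ynoic acid F2. Macrolactonisation under high dilution (Yamaguchi or Shiina conditions) brings the route back at cycloalkyne 30.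

2. Step 20 (directed epoxidation). What may go wrong: poor facial selectivity if the C4 methylene on the attacked face opposes delivery from C8–O, or oxidation of the allylic alcohol to the enone in place of oxygen transfer. Fallback: change from substrate control to catalyst control. It sets out from 32 and comes back at 33: the epoxidation is run with a vanadium catalyst that carries a chiral bishydroxamic acid ligand (VO(OiPr)3, ligand, t-BuOOH, toluene, 0 °C), the ligand enantiomer being chosen so that catalyst and the C8 carbinol favour the same alkene face. It makes no new compound (F0).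

3. Step 16 (esterification through the activated Z-enoyl group). What may go wrong: reversible conjugate addition of DMAP to the acylpyridinium ion, or γ-deprotonation, may isomerise the 2Z-enoate to 2E or move the double bond out of conjugation. Fallback: activate the alcohol instead of the acid and invert C23. It sets out from aldehyde 25 and acid 10, with (S)-hex-5-en-2-ol, the commercial enantiomer of 11. Radical hydrobromination as in step 6 gives (S)-6-bromohexan-2-ol F3, and triphenylphosphine as in step 7 gives [(5S)-5-hydroxyhexyl]triphenylphosphonium bromide F4. NaHMDS gives the ylide alkoxide sodium (S)-6-(triphenylphosphoranylidene)hexan-2-olate F5, which with 25 as in step 15 gives (2S,6Z,16R,17R)-16-[(tert-butyldimethylsilyl)oxy]-17-[(triethylsilyl)oxy]icos-6-en-18-yn-2-ol F6. Mitsunobu esterification of F6 with acid 10 (PPh3, DIAD, toluene, 0 °C to rt) proceeds with inversion at C23 and without acyl activation, and comes back at diyne ester 29.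

Further compounds

F1 | step 17 | methyl (2Z,5S,8R,9R,18Z,23R)-5,9-bis[(tert-butyldimethylsilyl)oxy]-23-hydroxy-8-[(triethylsilyl)oxy]tetracosa-2,18-dien-6-ynoate | C[C@@H](O)CCC/C=C\CCCCCCCC[C@@H](O[Si](C)(C)C(C)(C)C)[C@H](O[Si](CC)(CC)CC)C#C[C@@H](O[Si](C)(C)C(C)(C)C)C/C=C\C(=O)OC
F2 | step 17 | (2Z,5S,8R,9R,18Z,23R)-5,9-bis[(tert-butyldimethylsilyl)oxy]-23-hydroxy-8-[(triethylsilyl)oxy]tetracosa-2,18-dien-6-ynoic acid | C[C@@H](O)CCC/C=C\CCCCCCCC[C@@H](O[Si](C)(C)C(C)(C)C)[C@H](O[Si](CC)(CC)CC)C#C[C@@H](O[Si](C)(C)C(C)(C)C)C/C=C\C(=O)O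
F0 | step 20 | none | none
F3 | step 16 | (S)-6-bromohexan-2-ol | C[C@H](O)CCCCBr
F4 | step 16 | [(5S)-5-hydroxyhexyl]triphenylphosphonium bromide | C[C@H](O)CCCC[P+](c1ccccc1)(c1ccccc1)c1ccccc1.[Br-]
F5 | step 16 | sodium (S)-6-(triphenylphosphoranylidene)hexan-2-olate | C[C@H]([O-])CCCC=P(c1ccccc1)(c1ccccc1)c1ccccc1.[Na+]
F6 | step 16 | (2S,6Z,16R,17R)-16-[(tert-butyldimethylsilyl)oxy]-17-[(triethylsilyl)oxy]icos-6-en-18-yn-2-ol | C[C@H](O)CCC/C=C\CCCCCCCC[C@@H](O[Si](C)(C)C(C)(C)C)[C@H](O[Si](CC)(CC)CC)C#CC
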